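Count what the side step takes.

substrate 0.20 M; time 3.0 d

    substrate → intermediate (k1 = 2.5 × 10⁻⁴ min⁻¹)
    intermediate ⇌ isomer of the product (K2 = 6.2, k2 = 1.2 × 10⁻⁴ min⁻¹)
    substrate + target ⇌ idle adduct, settled at all times (K3 = 20 L mol⁻¹)
    substrate + target → side product (k4 = 0.0038 L mol⁻¹ min⁻¹)
    intermediate ⇌ target (K5 = 0.70, k5 = 8.4 × 10⁻⁴ min⁻¹)

- percent here means substrate units held: one idle adduct or side product counts as two
- what is said of target includes idle adduct
- in an amount of target, one idle adduct counts as one target
- what has gone from substrate into another species counts as reacted, even if it can come back
- run time (flask): 3.0 d

- conversion of substrate at 3.0 d
- amount of target at 3.0 d, in percent of the substrate charged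
- amount of intermediate at 3.0 d, in percent of the substrate charged
- amount of side product at 3.0 d, in percent of the substrate charged
- amount of target if the flask were left three thousand times as long, in percent of the substrate charged

Two of us disagree over the last question. One pairs the target with the intermediate and sets the isomer aside: the forward half-life of intermediate towards target is 0.57 d, shorter than the 4.0 d towards isomer. The other answers that a half-life of days is a matter of waiting, and the question asks for a long wait.

Both need the same figure, so I reckon it by hand. Substrate leaves by its first-order step and by the step with target. Both rates carry free [substrate], so it cancels from their ratio, and what remains is free [target]. Replace that curve by its mean, taken when half of the charge has left substrate. Then 0.100 M stands as free [substrate], and as many substrate units lie elsewhere; I count them in intermediate, free target and idle adduct, leaving the isomer out. Intermediate and free target relax in 0.236 d, short against the run, so I set free [target] at 0.70 times [intermediate]. The adduct balance sets [idle adduct] at 2.00 times free [target], and each idle adduct holds two units. Mean free [target] is therefore 0.0156 M, which gives 0.236 side-step events per passage through the first step: the side ratio, a selectivity factor.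

Each event puts two substrate units into side product. A flask run out therefore holds 38.2% as side product and 61.8% as intermediate, isomer and target. The first view splits that material between intermediate and target by 0.70 and makes target 25.4%. The second gives it 8.86% of that material, so 5.47%, and I commit to this.

The forecast takes the second side. It gives 5.9%, which is 0.42 percentage points above my figure, on the grounds that the material “settles into the intermediate, isomer and target”. For the three-day flask it gives conversion 75.5%, target 22.5%, intermediate 19.8% and side product 14%.

The simulation gives 75.8%, 22.8%, 20.0%, 13.7%, and 5.78% for the long wait, so the second view wins. The first keeps the days of the run: at 3.00 d target stands at 22.8%, adduct counted, above the isomer's 7.98%. That is kinetic control, and thermodynamic control comes later. Read back through the target's share, the long-wait figure means a side ratio of 0.210, against 0.236 reckoned, so my mean stood somewhat high.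

Now the flask charged with 0.080 M. There mean free [target] is 0.00993 M and the side ratio 0.151. Scaling the three-day side product by the run-out shares gives 9.41%; that flask computes to 8.71%.

Its constants are assumed; no experiment stands behind them.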